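- 0.0250 M of turnover, half of the charge of starting material, is the balance mark of these flasks: the adduct constant times the charge is 60, far above 1, so each first product released ties up about one more starting material, and about two leave free solution per turn of the enzyme.

all flasks: starting material 0.050 M; free enzyme 5.0 µM; time 5.0 min
- Wednesday's: second substrate 0.100 M
- Monday's: second substrate 0.150 M
- Sunday's: second substrate 0.230 M

    starting material + free enzyme ⇌ first complex (K1 = 14.6 /M, k1 = 89900 /M/s)
    starting material + first product ⇌ idle adduct, settled at all times (K2 = 1190 /M)
    second complex → free enzyme + target (k3 = 109 /s)
    first complex → loaded enzyme + first product (k4 = 306 /s)
    second substrate + loaded enzyme ⇌ second complex (K5 = 17 /M, k5 = 2.96 × 10⁵ /M/s)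
    target → over-reaction product (k6 = 0.0304 /s)

- what is said of first product includes idle adduct
- what has gone from starting material into another species counts as reacted, even if it can come back
- run time (Wednesday's): 5.0 min

1. part of the starting material that has reacted at the end, Wednesday's
2. part of the starting material that has reacted at the end, Monday's
3. part of the starting material that has reacted at the end, Sunday's
4. what raising the concentration of second substrate from its lowest to its highest value here does to the part of the starting material that has reacted (changes below 5 percentage points count as none) (it rises / it falls / no change)

- Slope at the start, Wednesday's: 4.73% of first complex goes on, which makes the effective capture constant of starting material 4260 /M/s, and second complex likewise gives 1840 /M/s for second substrate.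
- In this ping-pong cycle the two capture waits at the charges and the two release times add up to one turn in 0.0226 s, so Wednesday's enzyme releases first product at 2.22 × 10⁻⁴ M/s.
- The knee, Wednesday's: at that slope the balance mark takes 1.88 min; this is the knee time, the balance mark over the starting rate of release.
- At the mark, free starting material equals free first product, and the adduct balance puts it at 8.37% of the charge, a level with no second substrate in it.
- Beyond the knee, free first product grows and the balance presses free starting material lower.
- Wednesday's run is longer than the knee time, at 2.66 knee times, so this reckoning commits to more than 91.6% reacted and stops at that floor.
- Sunday's second substrate shortens the reckoned knee time to 1.63 min; the run is longer than the knee time in Wednesday's and in Sunday's, so the reckoning expects no change.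
- The forecast goes beyond that floor, with 97.3%, 97.5% and 97.6%, trend no change, on the grounds that “Each turnover releases first product, which ties up roughly one more starting material in the idle adduct”.
- The flasks give 97.4%, 97.6% and 97.7%, a change of 0.27 percentage points, so no change.
- At 2.50 min, 1.33 knee times, Wednesday's target and over-reaction product together hold 48.0% of the charge, less than the mark of 50.0%, with free starting material at 10.6%. With 3.0 × 10⁻⁶ M of free enzyme the knee time stretches to 3.13 min, so 5.0 min is 1.60 knee times, and that neighbour flask stands just past the mark with 51.9% in those two products, free starting material at 6.7%, below the knee level, and 93.3% reacted.

The constants were chosen freely; the rest is arithmetic.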